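(The numbers of this flask belong to no real substance; the rest is arithmetic.)

- A neighbour of ochre, the same flask with 0.24 M of nucleophile, comes at the end; first come the flasks you are asked about.

common to all: solid electrophile 0.20 M; gas 79 mM (held); time 12 h
- red: nucleophile 0.300 M
- green: nucleophile 1.20 M
- ochre: nucleophile 0.600 M

    electrophile + nucleophile → acid set free + target (k1 = 0.44 /M/h)
    nucleophile + acid set free ⇌ protonated nucleophile, settled at all times (K2 = 2500 /M)
    acid set free + free base ⇌ salt of the base, settled at all times (K3 = 35 /M)
    electrophile + target ⇌ idle adduct, settled at all times (K4 = 8.3 /M)
    gas ⇌ free base, rate k5*(csat - [free base]) (k5 = 6.3 /h, csat = 79 mM)
    solid electrophile ⇌ electrophile, rate k6*(cs6 - [electrophile]) while solid is left; crystals form when [electrophile] > cs6 (cs6 = 0.10 M, k6 = 0.071 /h)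

- percentages count the solid electrophile that a species holds: one idle adduct counts as two
- target is meant together with its idle adduct
- solid, in amounts per volume of the solution: solid electrophile
- at the start none of free base is dissolved
- at the start none of the solid electrophile is in solution
- what has only dissolved of solid electrophile counts as not reacted
- in an amount of target, one idle adduct counts as one target
- apart from what has only dissolved, what has gone from solid electrophile into another species counts as reacted, even if it can come back
- run time (red): 12 h

- part of the solid electrophile that has reacted (what has only dissolved counts as not reacted) at the end, red
- part of the solid electrophile that has reacted (what has only dissolved counts as not reacted) at the end, green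
- part of the solid electrophile that has reacted (what has only dissolved counts as not reacted) at the end, ochre
- what raising the concentration of nucleophile from its lowest to its highest value here does to the part of the solid electrophile that has reacted (what has only dissolved counts as not reacted) (changes below 5 percentage points count as none) (it rises / it falls / no change)

- Take the main step by itself in red. With the electrophile wholly in solution and the nucleophile as charged, its pseudo-first-order half-life is 5.3 h, so 12 h would turn over 79.5% of the charge.
- Add dissolution. Supply cannot exceed 0.00710 M/h, so at most 42.6% of the charge enters solution in red, and solid stays. Neither step is rate-limiting by itself in red: the coefficient of dissolution, 0.071 /h, and the 0.132 /h at which the nucleophile removes dissolved electrophile differ by a factor of 1.86.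
- Now divide the rate of making by the rate of dissolution and set the ratio to one, as in a steady-state treatment of an enzyme intermediate. Time drops out and leaves the balance level: solubility times dissolution coefficient, over dissolution coefficient plus rate constant times c(nucleophile), the c(electrophile) at which making equals supply. It is 0.0350 M in red, 0.0212 M in ochre and 0.0119 M in green.
- The level is approached with a time constant of 4.93 h in red. Integrating the making over that approach gives, by my reckoning, 0.0346 M of target in red. That is 17.3% reacted, and the same closed form gives 25.4% in ochre and 32.3% in green, a rise of 15 percentage points.
- Add the rest. In red, 750 against 2.77 sends nearly all the acid set free to a second nucleophile, so on my estimate of the target free nucleophile falls by about 23.1% over the run, which slows the making. The idle adduct pulls the other way, adding about 5.03% of the charge. With the two opposed, I keep my three numbers.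
- The forecast gives 18.2%, 25.8% and 32.6% for red, ochre and green, with the trend it rises, and its grounds part from mine on one point, for it says: “Dissolution limits the process.”
- The simulation gives 18.1%, 25.8% and 32.5%, and the trend it rises by 14 points.
- In green, solid stood at 80.5% and then 61.6% of the charge, so dissolution ran throughout, while electrophile held 5.52% and then 5.91%, beside a balance level of 5.93%. In red, electrophile reached 15.5% beside 17.5%. For the neighbour of ochre, the balance level is 0.0402 M, the same closed form gives 14.9% reacted, and that flask stood at 15.7%.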